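## Structural features

The target is a 2,3-dihydrobenzofuran: ring A is the benzene ring (C3a, C4–C7, C7a) and ring B holds O1, C2 and C3. Ring A is fully substituted, with hydroxyls at C4 and C6, an isobutyryl group at C5 between them, the ring-B oxygen at C7a, and at C7 a methylene bridge to C3' of a 6-ethyl-4-hydroxy-5-methyl-2-pyrone (ring C). Ring A is therefore an acylphloroglucinol in which the oxygen para to the acyl group is tied into ring B. The only stereocentre is C2 (R), which carries the isopropenyl group. It has no neighbouring stereocentre, so its configuration must come from a reagent or a catalyst. The fragile parts are the allylic aryl ether at C2 with its 1,1-disubstituted alkene (ionisation, hydration or ring opening in acid), the electron-rich ring A, the enolic 4-hydroxypyrone, and the methylene bridge, which can exchange partners under forcing conditions. The real difficulty is to set C2 with enantiocontrol on a ring that carries three differentiated oxygens, and then to finish with mild deprotections only. The key step uses the fact that C3 is a benzylic CH2 on C3a while C2 is the carbon next to O1: a carbene centre at C3 can reach a C–H bond of the O1–CH2 group five atoms away, so the C2–C3 bond, ring B and the stereocentre arise together.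

## Logic of the disconnections

**23 to 16 and 21.** The C7–CH2 bond of the bridge is cut. C7 is the only unsubstituted carbon of ring A and lies between two oxygens, and C3' of the pyrone is the α-carbon of a vinylogous acid, so both are natural nucleophiles toward a one-carbon electrophile. The cut divides the molecule into two halves of similar size and makes the route convergent. The forward step must attach the one-carbon unit to one partner first (21) and release it as electrophile 22 in the presence of 16 without acid that would harm C2 or the alkene.

**21 to 20, then 20 to 18 and 19, then 18 to 17.** First the C3'–CH2 bond is cut, then ring C at C4'–C5' and O1'–C2'. Ring C becomes a malonyl unit (19) plus the enol derivative (18) of a symmetric ketone (17), so no regiochemical question arises. The forward steps need C-acylation of 18 before ring closure and a single aminomethylation of 20.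

**16 to 15 to 14 to 13.** Only functional groups change: two aryl O–Si bonds, the C=C bond traced back to a tertiary C–OH, and one alkyl O–Si bond. The alkene must be absent during the key step, and the phenols must be masked while the carbinol is dehydrated. The forward steps need selective cleavage of an alkyl triethylsilyl ether beside two aryl silyl ethers, and elimination toward a methyl group and not toward C2.

**13 to 10 (through 12 and 11).** The C2–C3 bond is cut. This removes ring B and the only stereocentre at once and leaves an achiral, fully substituted benzaldehyde derivative whose ether side chain has no stereochemical element. The forward step needs a catalyst that distinguishes the two enantiotopic hydrogens of the O–CH2 group, slow delivery of 12, and a substrate with no other C–H bond at the same distance, no alkene and no free hydroxyl. 10 is built to meet this: silicon on both phenolic oxygens, a quaternary carbon next to the reacting CH2, and the future alkene stored as a silyl-protected carbinol. The salt 11 is made with NaH in an aprotic medium, because aryl silyl ethers ortho to carbonyl groups would not survive an alkoxide in alcohol.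

**10 to 9 to 8 to 7.** The C=N bond and three O–Si bonds are cut. The aldehyde is the one-carbon handle that becomes C3. The phenols are silylated first with a reagent that ignores tertiary alcohols, and the carbinol second with a silyl triflate. The forward steps need condensation at the aldehyde only (the ketone is flanked by two ortho substituents) and conditions that spare the aryl silyl ethers.

**7 to 5.** The bond between the ring and the formyl carbon is cut. 5 is symmetric, so its two free ring carbons are equivalent and the position of formylation is not in question. The forward step needs a single formylation that tolerates the tertiary carbinol.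

**5 to 3 and 4.** The aryl O–CH2 bond is cut. The para hydroxyl of 3 is the only one not hydrogen-bonded to the ketone and is the most acidic, and 4 opens at its CH2 terminus to give the tertiary carbinol directly. The forward step needs alkylation at that oxygen only.

**3 to 1 and 2.** The bond from ring A to the acyl carbon is cut. 1 is threefold symmetric, so the acyl group that later sits at C5 is placed without any selectivity issue.

## Other disconnections considered

**Alternative 1:** The cut runs through ring C at C4'–C5' and O1'–C2'. The pyrone would be built last on a ring-A fragment that already carries the bridge carbon inside an arylmethylmalonyl unit. In the forward direction the dichloride A2 would acylate silyl enol ether 18 at carbon, and the enol oxygen so formed would close on the second acyl chloride to give the bis(methoxymethyl) ether A1, from which acid would release 23.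
- In its favour: the bridge carbon is attached to C7 by ordinary malonate chemistry and never passes through a free methylene electrophile, so symmetric bis-adducts cannot form. On this point it is better than the chosen plan. The ring-forming reaction is of the same type as step 12, so on mechanism the two are equal.
- Against it here: an acid dichloride, and the HCl it gives off, must be made and handled beside two acetal protecting groups, an isopropenyl group and an allylic aryl ether. The final acetal cleavage needs protic acid that endangers C2 and the alkene, whereas the chosen plan ends with buffered fluoride and a neutral thermal coupling.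
- Step economy: the chiral fragment would be carried through C7 functionalisation, malonate formation, saponification, chlorination, annulation and deprotection, against the single coupling step 14.
- Structure: it leaves ring B and C2 unsolved, so an enantioselective step such as step 7 would still be needed.

**Alternative 2:** The cut removes ring A. C6–C7, C3a–C7a and C5–C6 would form from the tethered cyclobutenone–alkynyl ether A4 in one benzannulation cascade: ring opening of the four-membered ring under irradiation, [2+2] addition to the tethered alkyne, a second ring opening, 6π closure and tautomerisation. This would give phenol A3 with rings A and B made together.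
- In its favour: the C2 stereocentre comes from a chiral alcohol made before the cascade, so enantiocontrol does not rest on an untested catalyst-controlled insertion. Here it is better than the chosen plan. The pyrone is already at C7, so no bridging step is needed, and the cascade is a well-precedented pericyclic sequence.
- Against it here: an alkynyl ether of a secondary alcohol with β-hydrogens tends to lose a ketene by a retro-ene path on warming, which the later stages of the cascade require. The 2-pyrone chromophore is exposed to the light. A3 still lacks the C5 isobutyryl group, so an acylation must be run on a substrate that carries a triethylsilyl ether and a pyrone. An aryl ethyl ether and a pyrone methyl ether must finally be cleaved with Lewis acids that the isopropenyl dihydrofuran does not tolerate well.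
- Step economy: making A4 (an ynol ether at a hindered carbinol, a 2-alkyl-3-ethoxycyclobutenone, a propargylic pyrone) is clearly longer than the seven steps to 13.
- Structure: it is the more general construction of a hexasubstituted benzene, but ring A of the target is available as 1, so that generality gains nothing here.

**Alternative 3:** The cut is at C6–O and C5–C(=O): hydroxyl and acyl group would be delivered together to an aryne. Fluoride-induced elimination of silyl triflate A6 would give aryne A7. 2-Methylpropanoic acid A8 would add with its oxygen at C6, meta to the C4 alkoxy group as the distortion of such an aryne directs, and the aryl anion at C5 would take over the acyl group to give ketone A5.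
- In its favour: it is a known reaction type, its regiochemistry is set by an existing substituent, and it places a hindered ketone between two oxygens without electrophilic substitution. On precedent it is better than step 7.
- Against it here: the bond it makes is the easiest one in the chosen plan (step 1 on a symmetric ring), so nothing is gained. A6 already contains ring B, C2 and the isopropenyl group, which would have to come from some other enantioselective route, and an ortho-silyl aryl triflate must be assembled on that fragment. Acyl transfer competes with simple O-arylation and with protonation of the aryl anion, and it needs heat.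
- Step economy: acetal removal with acid and the C7 bridging still follow, so it is at best equal in the endgame and longer overall.

Key step: step 7

Remark on the chemistry: Rh2(S-PTAD)4 is assumed to give the (R) configuration at C2; if the sense of induction is the opposite, Rh2(R-PTAD)4 takes its place and nothing else changes.

Remark on names: 10 is named as a benzaldehyde derivative (2,4-disilyloxy, 3-acyl, 6-alkoxy); the ring-A locants of the target apply from 13 onward, where C2 is R throughout because O1 > side-chain carbon > C3 > H holds for both the silyloxypropyl and the isopropenyl group.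

## Steps

Step 1
Reactants: 1 phloroglucinol; 2 isobutyryl chloride
Product: 3 2-methyl-1-(2,4,6-trihydroxyphenyl)propan-1-one
Conditions: AlCl3, PhNO2/CH2Cl2, rt→60 °C; aq. HCl
Reagents that add atoms: none
Why: Friedel–Crafts acylation of a threefold symmetric triphenol; all ring carbons are equivalent and the first acyl group deactivates the ring toward a second.

Step 2
Reactants: 3 2-methyl-1-(2,4,6-trihydroxyphenyl)propan-1-one; 4 isobutylene oxide
Product: 5 1-[2,6-dihydroxy-4-(2-hydroxy-2-methylpropoxy)phenyl]-2-methylpropan-1-one
Conditions: K2CO3 (0.3 equiv), DMF, 70 °C, sealed tube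
Reagents that add atoms: none
Why: Phenoxide opening of an epoxide by SN2 attack at the unhindered CH2; the para hydroxyl is the most acidic and the only one not chelated to the ketone, and once it is alkylated the two chelated hydroxyls are poor nucleophiles.

Step 3
Reactants: 5 1-[2,6-dihydroxy-4-(2-hydroxy-2-methylpropoxy)phenyl]-2-methylpropan-1-one
Product: 7 2,4-dihydroxy-6-(2-hydroxy-2-methylpropoxy)-3-(2-methylpropanoyl)benzaldehyde, via iminium salt 6 (not isolated)
Conditions: POCl3 (1.2 equiv), DMF, MeCN, 0 °C→rt; then H2O, 50 °C
Reagents that add atoms: N,N-dimethylformamide CN(C)C=O; water O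
Why: Vilsmeier–Haack formylation of an acylphloroglucinol; the two free ring carbons are equivalent by symmetry, the iminium group deactivates the ring toward a second attack, and the hindered tertiary carbinol should react far more slowly with the limited amount of chloroiminium reagent than the ring carbon does.

Step 4
Reactants: 7 2,4-dihydroxy-6-(2-hydroxy-2-methylpropoxy)-3-(2-methylpropanoyl)benzaldehyde
Product: 8 2,4-bis(tert-butyldimethylsilyloxy)-6-(2-hydroxy-2-methylpropoxy)-3-(2-methylpropanoyl)benzaldehyde
Conditions: TBSCl, imidazole, DMAP (cat.), DMF, rt→40 °C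
Reagents that add atoms: tert-butyldimethylsilyl chloride CC(C)(C)[Si](C)(C)Cl
Why: Silylation of the two acidic phenols; TBSCl with imidazole does not silylate tertiary alcohols, so the carbinol stays free for a different silyl group.

Step 5
Reactants: 8 2,4-bis(tert-butyldimethylsilyloxy)-6-(2-hydroxy-2-methylpropoxy)-3-(2-methylpropanoyl)benzaldehyde
Product: 9 2,4-bis(tert-butyldimethylsilyloxy)-3-(2-methylpropanoyl)-6-[2-methyl-2-(triethylsilyloxy)propoxy]benzaldehyde
Conditions: TESOTf, 2,6-lutidine, CH2Cl2, −78→0 °C
Reagents that add atoms: triethylsilyl trifluoromethanesulfonate CC[Si](CC)(CC)OS(=O)(=O)C(F)(F)F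
Why: Silyl triflate silylation of a hindered tertiary alcohol; the hindered base does not enolise the diortho-substituted isopropyl ketone at low temperature.

Step 6
Reactants: 9 2,4-bis(tert-butyldimethylsilyloxy)-3-(2-methylpropanoyl)-6-[2-methyl-2-(triethylsilyloxy)propoxy]benzaldehyde
Product: 10 (E)-4-methyl-N'-{2,4-bis(tert-butyldimethylsilyloxy)-3-(2-methylpropanoyl)-6-[2-methyl-2-(triethylsilyloxy)propoxy]benzylidene}benzenesulfonohydrazide
Conditions: TsNHNH2, MgSO4, THF, rt→40 °C
Reagents that add atoms: 4-methylbenzenesulfonohydrazide Cc1ccc(cc1)S(=O)(=O)NN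
Why: Hydrazone condensation at the aldehyde only, since the ketone is shielded by two ortho substituents and an isopropyl group; the E isomer is the thermodynamic one, and the aprotic medium spares the aryl silyl ethers.

Step 7
Reactants: 10 (E)-4-methyl-N'-{2,4-bis(tert-butyldimethylsilyloxy)-3-(2-methylpropanoyl)-6-[2-methyl-2-(triethylsilyloxy)propoxy]benzylidene}benzenesulfonohydrazide
Product: 13 (R)-1-{4,6-bis(tert-butyldimethylsilyloxy)-2-[2-(triethylsilyloxy)propan-2-yl]-2,3-dihydro-1-benzofuran-5-yl}-2-methylpropan-1-one, via sodium salt 11 (not isolated), via aryldiazomethane 12 (not isolated)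
Conditions: NaH, THF, 0 °C, then evaporate; Rh2(S-PTAD)4 (2 mol %), BnEt3NCl (10 mol %), PhCF3, 40 °C
Reagents that add atoms: none
Why: Proposed new method: NaH converts 10 into salt 11, which under phase transfer loses sulfinate (Bamford–Stevens) and feeds aryldiazomethane 12 slowly to the chiral divalent-rhodium carboxylate; loss of N2 gives an electrophilic rhodium carbene at C3 that draws a hydride-like hydrogen from the O1–CH2 group through a three-centre transition state while the C2–C3 bond forms. The closest known reaction types are the enantioselective 1,5 C–H insertion of donor-substituted rhodium carbenes into ether C–H bonds, which gives 2,3-dihydrobenzofurans, and the thermal cyclisation of 2-alkoxybenzaldehyde tosylhydrazone salts; new here is enantiocontrol with a carbene that carries only an aryl group and hydrogen. Ring B closes in the five-membered 1,5 mode, the only one open at that distance, because the neighbouring carbinol carbon is quaternary and the C4 oxygen carries silicon and no C–H. Insertion into the silyl methyl groups would need six- or seven-membered transition states and lacks activation by a heteroatom. The C2 stereocentre is set by the catalyst, which must distinguish the two enantiotopic hydrogens of the O1–CH2 group, and the bulky quaternary silyloxy substituent on that carbon gives the chiral pocket a large group to orient. Azine and stilbene formation is held back by the low stationary concentration of 12, and cyclopropanation is excluded because the alkene is stored as a protected carbinol. The aryl silyl ethers tolerate NaH in an aprotic medium, which is why no alkoxide base is used.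

Step 8
Reactants: 13 (R)-1-{4,6-bis(tert-butyldimethylsilyloxy)-2-[2-(triethylsilyloxy)propan-2-yl]-2,3-dihydro-1-benzofuran-5-yl}-2-methylpropan-1-one
Product: 14 (R)-1-[4,6-bis(tert-butyldimethylsilyloxy)-2-(2-hydroxypropan-2-yl)-2,3-dihydro-1-benzofuran-5-yl]-2-methylpropan-1-one
Conditions: CSA (cat.), MeOH/CH2Cl2, 0 °C
Reagents that add atoms: none
Why: Acid-catalysed methanolysis of a silyl ether; an alkyl triethylsilyl ether is far more acid-labile than aryl tert-butyldimethylsilyl ethers, and C2 is not involved.

Step 9
Reactants: 14 (R)-1-[4,6-bis(tert-butyldimethylsilyloxy)-2-(2-hydroxypropan-2-yl)-2,3-dihydro-1-benzofuran-5-yl]-2-methylpropan-1-one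
Product: 15 (R)-1-[4,6-bis(tert-butyldimethylsilyloxy)-2-(prop-1-en-2-yl)-2,3-dihydro-1-benzofuran-5-yl]-2-methylpropan-1-one
Conditions: Burgess reagent, PhMe, 70 °C
Reagents that add atoms: none
Why: Burgess dehydration by intramolecular syn-elimination; six methyl hydrogens compete with the single C2–H, whose loss would give an exocyclic enol ether, and this is the usual way from 2-(2-hydroxypropan-2-yl)dihydrobenzofurans to their isopropenyl analogues, with C2 untouched and its configuration kept.

Step 10
Reactants: 15 (R)-1-[4,6-bis(tert-butyldimethylsilyloxy)-2-(prop-1-en-2-yl)-2,3-dihydro-1-benzofuran-5-yl]-2-methylpropan-1-one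
Product: 16 (R)-1-[4,6-dihydroxy-2-(prop-1-en-2-yl)-2,3-dihydro-1-benzofuran-5-yl]-2-methylpropan-1-one
Conditions: TBAF, AcOH, THF, 0 °C
Reagents that add atoms: none
Why: Fluoride cleavage of aryl silyl ethers; the acetic acid buffer keeps the medium near neutral, so neither the allylic ether at C2 nor the alkene is at risk.

Step 11
Reactants: 17 3-pentanone
Product: 18 trimethyl(pent-2-en-3-yloxy)silane (mixture of geometric isomers)
Conditions: TMSCl, NaI, Et3N, MeCN, rt
Reagents that add atoms: chlorotrimethylsilane C[Si](C)(C)Cl
Why: Soft enolisation and O-silylation of a symmetric ketone; both geometric isomers lead to the same pyrone.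

Step 12
Reactants: 18 trimethyl(pent-2-en-3-yloxy)silane; 19 malonyl dichloride
Product: 20 6-ethyl-4-hydroxy-5-methyl-2H-pyran-2-one
Conditions: Et2O, −78 °C→rt; H2O
Reagents that add atoms: none
Why: Known pyrone synthesis from a silyl enol ether and malonyl dichloride: C-acylation at the enol carbon forms C4'–C5', and closure of the new enol oxygen on the second acyl chloride forms O1'–C2'.

Step 13
Reactants: 20 6-ethyl-4-hydroxy-5-methyl-2H-pyran-2-one
Product: 21 3-[(dimethylamino)methyl]-6-ethyl-4-hydroxy-5-methyl-2H-pyran-2-one
Conditions: CH2=NMe2+ I−, Et3N, CH2Cl2, 0 °C→rt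
Reagents that add atoms: N,N-dimethylmethylideneammonium iodide (Eschenmoser's salt) C=[N+](C)C.[I-]
Why: Mannich reaction at C3', the nucleophilic α-carbon of the vinylogous acid; the preformed iminium salt avoids free formaldehyde and hence bis-pyrone formation.

Step 14
Reactants: 16 (R)-1-[4,6-dihydroxy-2-(prop-1-en-2-yl)-2,3-dihydro-1-benzofuran-5-yl]-2-methylpropan-1-one; 21 3-[(dimethylamino)methyl]-6-ethyl-4-hydroxy-5-methyl-2H-pyran-2-one
Product: 23 3-{[(2R)-4,6-dihydroxy-5-(2-methylpropanoyl)-2-(prop-1-en-2-yl)-2,3-dihydro-1-benzofuran-7-yl]methyl}-6-ethyl-4-hydroxy-5-methyl-2H-pyran-2-one, via methylenepyrandione 22 (not isolated)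
Conditions: 1,4-dioxane, 80 °C
Reagents that add atoms: none
Why: Mannich-base elimination followed by conjugate addition, the established way to bridge acylphloroglucinols and 4-hydroxypyrones with a methylene group; thermal loss of dimethylamine from 21 gives the Michael acceptor 22, which is taken up by C7, the only free and strongly activated carbon of ring A, under neutral conditions that leave C2 and the alkene alone.

## Compound list

1 | phloroglucinol (benzene-1,3,5-triol) | Oc1cc(O)cc(O)c1 | starting material
2 | isobutyryl chloride (2-methylpropanoyl chloride) | CC(C)C(=O)Cl | starting material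
3 | 2-methyl-1-(2,4,6-trihydroxyphenyl)propan-1-one | CC(C)C(=O)c1c(O)cc(O)cc1O | intermediate
4 | isobutylene oxide (2,2-dimethyloxirane) | CC1(C)CO1 | starting material
5 | 1-[2,6-dihydroxy-4-(2-hydroxy-2-methylpropoxy)phenyl]-2-methylpropan-1-one | CC(C)C(=O)c1c(O)cc(OCC(C)(C)O)cc1O | intermediate
6 | N-{[2,4-dihydroxy-6-(2-hydroxy-2-methylpropoxy)-3-(2-methylpropanoyl)phenyl]methylidene}-N-methylmethanaminium chloride | CC(C)C(=O)c1c(O)cc(OCC(C)(C)O)c(C=[N+](C)C)c1O.[Cl-] | intermediate (not isolated)
7 | 2,4-dihydroxy-6-(2-hydroxy-2-methylpropoxy)-3-(2-methylpropanoyl)benzaldehyde | CC(C)C(=O)c1c(O)cc(OCC(C)(C)O)c(C=O)c1O | intermediate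
8 | 2,4-bis(tert-butyldimethylsilyloxy)-6-(2-hydroxy-2-methylpropoxy)-3-(2-methylpropanoyl)benzaldehyde | CC(C)C(=O)c1c(O[Si](C)(C)C(C)(C)C)cc(OCC(C)(C)O)c(C=O)c1O[Si](C)(C)C(C)(C)C | intermediate
9 | 2,4-bis(tert-butyldimethylsilyloxy)-3-(2-methylpropanoyl)-6-[2-methyl-2-(triethylsilyloxy)propoxy]benzaldehyde | CC(C)C(=O)c1c(O[Si](C)(C)C(C)(C)C)cc(OCC(C)(C)O[Si](CC)(CC)CC)c(C=O)c1O[Si](C)(C)C(C)(C)C | intermediate
10 | (E)-4-methyl-N'-{2,4-bis(tert-butyldimethylsilyloxy)-3-(2-methylpropanoyl)-6-[2-methyl-2-(triethylsilyloxy)propoxy]benzylidene}benzenesulfonohydrazide | CC(C)C(=O)c1c(O[Si](C)(C)C(C)(C)C)cc(OCC(C)(C)O[Si](CC)(CC)CC)c(/C=N/NS(=O)(=O)c2ccc(C)cc2)c1O[Si](C)(C)C(C)(C)C | intermediate (precursor of the key step)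
11 | sodium salt of 10 (deprotonated at the sulfonamide nitrogen) | CC(C)C(=O)c1c(O[Si](C)(C)C(C)(C)C)cc(OCC(C)(C)O[Si](CC)(CC)CC)c(/C=N/[N-]S(=O)(=O)c2ccc(C)cc2)c1O[Si](C)(C)C(C)(C)C.[Na+] | intermediate (not isolated)
12 | 1-{3-(diazomethyl)-2,6-bis(tert-butyldimethylsilyloxy)-4-[2-methyl-2-(triethylsilyloxy)propoxy]phenyl}-2-methylpropan-1-one | CC(C)C(=O)c1c(O[Si](C)(C)C(C)(C)C)cc(OCC(C)(C)O[Si](CC)(CC)CC)c(C=[N+]=[N-])c1O[Si](C)(C)C(C)(C)C | intermediate (not isolated)
13 | (R)-1-{4,6-bis(tert-butyldimethylsilyloxy)-2-[2-(triethylsilyloxy)propan-2-yl]-2,3-dihydro-1-benzofuran-5-yl}-2-methylpropan-1-one | CC(C)(O[Si](CC)(CC)CC)[C@H]1Cc2c(O[Si](C)(C)C(C)(C)C)c(C(=O)C(C)C)c(O[Si](C)(C)C(C)(C)C)cc2O1 | intermediate (product of the key step)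
14 | (R)-1-[4,6-bis(tert-butyldimethylsilyloxy)-2-(2-hydroxypropan-2-yl)-2,3-dihydro-1-benzofuran-5-yl]-2-methylpropan-1-one | CC(C)(O)[C@H]1Cc2c(O[Si](C)(C)C(C)(C)C)c(C(=O)C(C)C)c(O[Si](C)(C)C(C)(C)C)cc2O1 | intermediate
15 | (R)-1-[4,6-bis(tert-butyldimethylsilyloxy)-2-(prop-1-en-2-yl)-2,3-dihydro-1-benzofuran-5-yl]-2-methylpropan-1-one | C=C(C)[C@H]1Cc2c(O[Si](C)(C)C(C)(C)C)c(C(=O)C(C)C)c(O[Si](C)(C)C(C)(C)C)cc2O1 | intermediate
16 | (R)-1-[4,6-dihydroxy-2-(prop-1-en-2-yl)-2,3-dihydro-1-benzofuran-5-yl]-2-methylpropan-1-one | C=C(C)[C@H]1Cc2c(O)c(C(=O)C(C)C)c(O)cc2O1 | intermediate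
17 | 3-pentanone | CCC(=O)CC | starting material
18 | trimethyl(pent-2-en-3-yloxy)silane (mixture of geometric isomers) | CC=C(CC)O[Si](C)(C)C | intermediate
19 | malonyl dichloride (propanedioyl dichloride) | O=C(Cl)CC(=O)Cl | starting material
20 | 6-ethyl-4-hydroxy-5-methyl-2H-pyran-2-one | CCc1oc(=O)cc(O)c1C | intermediate
21 | 3-[(dimethylamino)methyl]-6-ethyl-4-hydroxy-5-methyl-2H-pyran-2-one | CCc1oc(=O)c(CN(C)C)c(O)c1C | intermediate
22 | 6-ethyl-5-methyl-3-methylidene-2H-pyran-2,4(3H)-dione | CCC1=C(C)C(=O)C(=C)C(=O)O1 | intermediate (not isolated)
23 | 3-{[(2R)-4,6-dihydroxy-5-(2-methylpropanoyl)-2-(prop-1-en-2-yl)-2,3-dihydro-1-benzofuran-7-yl]methyl}-6-ethyl-4-hydroxy-5-methyl-2H-pyran-2-one | C=C(C)[C@H]1Cc2c(O)c(C(=O)C(C)C)c(O)c(Cc3c(O)c(C)c(CC)oc3=O)c2O1 | target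

## Step count and least certain steps

Total step count: 14. Longest linear sequence: 11 steps (steps 1 to 10, then step 14); steps 11 to 13 form the pyrone branch.

**Step 7 (key step, Proposed new method).**
- Most likely failure: the insertion may be too slow. The O1–CH2 hydrogens sit next to a quaternary carbon and are inductively deactivated by the β-silyloxy group, and the aryl(hydrogen) carbene is stabilised and only weakly electrophilic. Carbene dimerisation, attack on silyl methyl C–H bonds, or silyl transfer from the C4 oxygen to the hydrazone nitrogen of the salt could then take over. At 40 °C the two enantiotopic hydrogens may also be poorly distinguished.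
- Fallback (known chemistry, forming O1–C2 instead of C2–C3): it sets out from 3 and comes back at 14, bypassing steps 2 to 8. The para hydroxyl of 3 is alkylated with 3-chloro-3-methylbut-1-yne (CuCl2 cat., DBU, MeCN, 0 °C) to give 1-[2,6-dihydroxy-4-(2-methylbut-3-yn-2-yloxy)phenyl]-2-methylpropan-1-one F1. Silylation of the two chelated phenols (TBSOTf, 2,6-lutidine) gives 1-[2,6-bis(tert-butyldimethylsilyloxy)-4-(2-methylbut-3-yn-2-yloxy)phenyl]-2-methylpropan-1-one F2. Semihydrogenation (H2, Pd/CaCO3 poisoned with Pb(OAc)2, quinoline) gives 1-[2,6-bis(tert-butyldimethylsilyloxy)-4-(2-methylbut-3-en-2-yloxy)phenyl]-2-methylpropan-1-one F3. Aromatic Claisen rearrangement (PhMe, 110 °C) moves the allyl group to the ortho carbon and gives 1-[2,6-bis(tert-butyldimethylsilyloxy)-4-hydroxy-3-(3-methylbut-2-en-1-yl)phenyl]-2-methylpropan-1-one F4. In F4 only the oxygen that becomes O1 is free, so the later ring closure has one possible direction. Shi epoxidation (KHSO5, K2CO3 buffer, MeCN/H2O, 0 °C) with the enantiomer of the fructose-derived ketone, which by the usual spiro transition-state model should give the S epoxide, gives 1-{2,6-bis(tert-butyldimethylsilyloxy)-3-{[(2S)-3,3-dimethyloxiran-2-yl]methyl}-4-hydroxyphenyl}-2-methylpropan-1-one F5. The neighbouring phenoxide opens the oxirane at its secondary carbon in the 5-exo mode with inversion, in the buffer or on mild base, and gives 14.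

**Step 3.**
- Most likely failure: the chloroiminium reagent may be consumed by the tertiary carbinol, with substitution or elimination in the side chain. A second formylation at the remaining ring carbon, or attack at the enolisable ketone beside the free hydroxyl, is also possible.
- Fallback (protecting-group detour): it sets out from 5 and comes back at 7. TFAA with pyridine acylates all three hydroxyls to 1-[3,5-bis(trifluoroacetoxy)-4-(2-methylpropanoyl)phenoxy]-2-methylpropan-2-yl trifluoroacetate F6. Neutral aqueous work-up hydrolyses the two aryl esters and leaves 1-[3,5-dihydroxy-4-(2-methylpropanoyl)phenoxy]-2-methylpropan-2-yl trifluoroacetate F7. Vilsmeier–Haack formylation of F7, whose side chain no longer has a nucleophilic oxygen, gives 1-[2-formyl-3,5-dihydroxy-4-(2-methylpropanoyl)phenoxy]-2-methylpropan-2-yl trifluoroacetate F8. K2CO3 in MeOH at 0 °C removes the trifluoroacetyl group and gives 7.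

**Step 2.**
- Most likely failure: loss of site selectivity (alkylation at a chelated hydroxyl, double alkylation or C-alkylation) at the temperature that the sluggish epoxide opening needs.
- Fallback (side chain built in two stages): it sets out from 3 and comes back at 5. Alkylation with methyl bromoacetate (K2CO3, acetone, rt) is a fast SN2 reaction at room temperature, where the difference between the free and the chelated hydroxyls is largest, and gives methyl [3,5-dihydroxy-4-(2-methylpropanoyl)phenoxy]acetate F9. Excess MeMgBr (THF, 0 °C) first deprotonates both phenols, which turns the aryl ketone into an unreactive vinylogous carboxylate, and then adds twice to the ester to give 5.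

**Step 8.**
- Most likely failure: an aryl silyl group is lost together with the triethylsilyl group, above all the one on the C6 oxygen, which would expose a phenol to the dehydrating agent of step 9.
- Fallback (no selectivity required in the cleavage): it sets out from 13 and comes back at 14. Global desilylation (TBAF, AcOH, THF) gives (R)-1-[4,6-dihydroxy-2-(2-hydroxypropan-2-yl)-2,3-dihydro-1-benzofuran-5-yl]-2-methylpropan-1-one F10. TBSCl with imidazole, which silylates phenols and not tertiary alcohols, then gives 14.

**Step 14.**
- Most likely failure: self-condensation of the pyrone-derived electrophile with pyrone set free by retro-Mannich cleavage, O-alkylation in place of C-alkylation, or isomerisation of the isopropenyl dihydrofuran if the medium turns acidic.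
- Fallback (roles of the two partners reversed): it sets out from 16 and comes back at 23. Mannich reaction of 16 with Eschenmoser's salt at C7 gives (R)-1-{7-[(dimethylamino)methyl]-4,6-dihydroxy-2-(prop-1-en-2-yl)-2,3-dihydro-1-benzofuran-5-yl}-2-methylpropan-1-one F11. Heating F11 with pyrone 20 (1,4-dioxane, 80 °C) exchanges the amine for C3' of the pyrone by elimination and addition and gives 23; steps 13 and 14 are then not needed.

## Further compounds

F1 | step 7 | 1-[2,6-dihydroxy-4-(2-methylbut-3-yn-2-yloxy)phenyl]-2-methylpropan-1-one | CC(C)C(=O)c1c(O)cc(OC(C)(C)C#C)cc1O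
F2 | step 7 | 1-[2,6-bis(tert-butyldimethylsilyloxy)-4-(2-methylbut-3-yn-2-yloxy)phenyl]-2-methylpropan-1-one | CC(C)C(=O)c1c(O[Si](C)(C)C(C)(C)C)cc(OC(C)(C)C#C)cc1O[Si](C)(C)C(C)(C)C
F3 | step 7 | 1-[2,6-bis(tert-butyldimethylsilyloxy)-4-(2-methylbut-3-en-2-yloxy)phenyl]-2-methylpropan-1-one | CC(C)C(=O)c1c(O[Si](C)(C)C(C)(C)C)cc(OC(C)(C)C=C)cc1O[Si](C)(C)C(C)(C)C
F4 | step 7 | 1-[2,6-bis(tert-butyldimethylsilyloxy)-4-hydroxy-3-(3-methylbut-2-en-1-yl)phenyl]-2-methylpropan-1-one | CC(C)C(=O)c1c(O[Si](C)(C)C(C)(C)C)cc(O)c(CC=C(C)C)c1O[Si](C)(C)C(C)(C)C
F5 | step 7 | 1-{2,6-bis(tert-butyldimethylsilyloxy)-3-{[(2S)-3,3-dimethyloxiran-2-yl]methyl}-4-hydroxyphenyl}-2-methylpropan-1-one | CC(C)C(=O)c1c(O[Si](C)(C)C(C)(C)C)cc(O)c(C[C@@H]2OC2(C)C)c1O[Si](C)(C)C(C)(C)C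
F6 | step 3 | 1-[3,5-bis(trifluoroacetoxy)-4-(2-methylpropanoyl)phenoxy]-2-methylpropan-2-yl trifluoroacetate | CC(C)C(=O)c1c(OC(=O)C(F)(F)F)cc(OCC(C)(C)OC(=O)C(F)(F)F)cc1OC(=O)C(F)(F)F
F7 | step 3 | 1-[3,5-dihydroxy-4-(2-methylpropanoyl)phenoxy]-2-methylpropan-2-yl trifluoroacetate | CC(C)C(=O)c1c(O)cc(OCC(C)(C)OC(=O)C(F)(F)F)cc1O
F8 | step 3 | 1-[2-formyl-3,5-dihydroxy-4-(2-methylpropanoyl)phenoxy]-2-methylpropan-2-yl trifluoroacetate | CC(C)C(=O)c1c(O)cc(OCC(C)(C)OC(=O)C(F)(F)F)c(C=O)c1O
F9 | step 2 | methyl [3,5-dihydroxy-4-(2-methylpropanoyl)phenoxy]acetate | COC(=O)COc1cc(O)c(C(=O)C(C)C)c(O)c1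
F10 | step 8 | (R)-1-[4,6-dihydroxy-2-(2-hydroxypropan-2-yl)-2,3-dihydro-1-benzofuran-5-yl]-2-methylpropan-1-one | CC(C)(O)[C@H]1Cc2c(O)c(C(=O)C(C)C)c(O)cc2O1
F11 | step 14 | (R)-1-{7-[(dimethylamino)methyl]-4,6-dihydroxy-2-(prop-1-en-2-yl)-2,3-dihydro-1-benzofuran-5-yl}-2-methylpropan-1-one | C=C(C)[C@H]1Cc2c(O)c(C(=O)C(C)C)c(O)c(CN(C)C)c2O1
A1 | alternative 1 | 3-{[(2R)-4,6-bis(methoxymethoxy)-5-(2-methylpropanoyl)-2-(prop-1-en-2-yl)-2,3-dihydro-1-benzofuran-7-yl]methyl}-6-ethyl-4-hydroxy-5-methyl-2H-pyran-2-one | C=C(C)[C@H]1Cc2c(OCOC)c(C(=O)C(C)C)c(OCOC)c(Cc3c(O)c(C)c(CC)oc3=O)c2O1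
A2 | alternative 1 | 2-{[(2R)-4,6-bis(methoxymethoxy)-5-(2-methylpropanoyl)-2-(prop-1-en-2-yl)-2,3-dihydro-1-benzofuran-7-yl]methyl}propanedioyl dichloride | C=C(C)[C@H]1Cc2c(OCOC)c(C(=O)C(C)C)c(OCOC)c(CC(C(=O)Cl)C(=O)Cl)c2O1
A3 | alternative 2 | 3-({(2R)-4-ethoxy-6-hydroxy-2-[2-(triethylsilyloxy)propan-2-yl]-2,3-dihydro-1-benzofuran-7-yl}methyl)-6-ethyl-4-methoxy-5-methyl-2H-pyran-2-one | CC(C)(O[Si](CC)(CC)CC)[C@H]1Cc2c(OCC)cc(O)c(Cc3c(OC)c(C)c(CC)oc3=O)c2O1
A4 | alternative 2 | 3-(3-{[(2R)-1-(2-ethoxy-4-oxocyclobut-1-en-1-yl)-3-methyl-3-(triethylsilyloxy)butan-2-yl]oxy}prop-2-yn-1-yl)-6-ethyl-4-methoxy-5-methyl-2H-pyran-2-one | CC(C)(O[Si](CC)(CC)CC)[C@@H](CC1=C(OCC)CC1=O)OC#CCc1c(OC)c(C)c(CC)oc1=O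
A5 | alternative 3 | (R)-1-[6-hydroxy-4-(methoxymethoxy)-2-(prop-1-en-2-yl)-2,3-dihydro-1-benzofuran-5-yl]-2-methylpropan-1-one | C=C(C)[C@H]1Cc2c(OCOC)c(C(=O)C(C)C)c(O)cc2O1
A6 | alternative 3 | (R)-4-(methoxymethoxy)-2-(prop-1-en-2-yl)-5-(trimethylsilyl)-2,3-dihydro-1-benzofuran-6-yl trifluoromethanesulfonate | C=C(C)[C@H]1Cc2c(OCOC)c([Si](C)(C)C)c(OS(=O)(=O)C(F)(F)F)cc2O1
A7 | alternative 3 | (R)-5,6-didehydro-4-(methoxymethoxy)-2-(prop-1-en-2-yl)-2,3-dihydro-1-benzofuran | C=C(C)[C@H]1CC2=C(OCOC)C#CC=C2O1
A8 | alternative 3 | 2-methylpropanoic acid | CC(C)C(=O)O
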